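**Plan**

- The target, 6,7-dimethoxy-2-(2,3,4-trimethoxyphenyl)chromen-4-one, has no stereocentre and no stereogenic double bond, so only regiochemistry has to be controlled.
- The retrosynthesis first cuts O1–C2 of ring C (phenol adding to an ynone). It then cuts O1–C8a and C4–C4a together, which leads back to 4,5-dimethoxybenzyne and 3-(2,3,4-trimethoxyphenyl)propiolic acid.
- The enabling feature is that O1 (on C8a) and the carbonyl carbon C4 (on C4a) sit on adjacent carbons of ring A. This ortho oxygen/acyl pattern is what an aryne leaves after inserting into the C–O bond of a carboxyl group.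
- Forward, ring A is made as a 2-silylaryl triflate from 3,4-dimethoxyphenol (3 steps), and ring B with C2, C3 and C4 as the propiolic acid from 2,3,4-trimethoxybenzaldehyde (2 steps).
- The aryne insertion joins the two pieces as the 2-hydroxyaryl ynone, and ring C closes last by 6-endo oxa-Michael addition.
- The aryne is symmetric, so the 6,7-dimethoxy pattern results whichever aryne carbon takes the oxygen.

Key step: step 6

Remark: if part of the hydroxyaryl ynone has already cyclised to the flavone under the conditions of the key step, the mixture is taken into the last step as it is.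

**Route**

Step 1
Reactants: 1 3,4-dimethoxyphenol
Product: 2 2-bromo-4,5-dimethoxyphenol
Conditions: NBS (1.0 equiv), MeCN, −20 to 0 °C, dark
Reagents that add atoms: N-bromosuccinimide, O=C1CCC(=O)N1Br
Why: Electrophilic aromatic bromination goes to C6, ortho to the hydroxyl and para to the C3 methoxy group, because C2 is flanked by two substituents and C5 is meta to the hydroxyl, while one equivalent of NBS at low temperature should limit dibromination and oxidation to the quinone.

Step 2
Reactants: 2 2-bromo-4,5-dimethoxyphenol
Product: 3 (2-bromo-4,5-dimethoxyphenoxy)trimethylsilane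
Conditions: HMDS (1.5 equiv), THF, reflux; volatiles removed in vacuo, used crude
Reagents that add atoms: hexamethyldisilazane, C[Si](C)(C)N[Si](C)(C)C
Why: O-Silylation of a phenol with hexamethyldisilazane is driven by loss of ammonia and needs no added base, so the moisture-sensitive aryl silyl ether can be used after simple evaporation.

Step 3
Reactants: 3 (2-bromo-4,5-dimethoxyphenoxy)trimethylsilane
Product: 6 4,5-dimethoxy-2-(trimethylsilyl)phenyl trifluoromethanesulfonate, via aryllithium 4 (not isolated), via lithium 2-silylphenoxide 5 (not isolated)
Conditions: n-BuLi (1.1 equiv), THF, −100 to −80 °C; then Tf2O (1.2 equiv), −100 to −80 °C; cold aq NaHCO3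
Reagents that add atoms: trifluoromethanesulfonic anhydride, O=S(=O)(OS(=O)(=O)C(F)(F)F)C(F)(F)F
Why: Bromine–lithium exchange gives aryllithium 4, which undergoes the anionic 1,3 O-to-C silyl shift (retro-Brook rearrangement) to the more stable lithium phenoxide 5, and O-sulfonylation with Tf2O at low temperature then gives the 2-silylaryl triflate, the standard sequence for this class of aryne precursor.

Step 4
Reactants: 7 2,3,4-trimethoxybenzaldehyde
Product: 8 1-ethynyl-2,3,4-trimethoxybenzene
Conditions: dimethyl (1-diazo-2-oxopropyl)phosphonate (1.3 equiv), K2CO3 (2 equiv), MeOH, 0 °C to rt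
Reagents that add atoms: dimethyl (1-diazo-2-oxopropyl)phosphonate (Ohira–Bestmann reagent), COP(=O)(OC)C(=[N+]=[N-])C(C)=O
Why: In this Seyferth–Gilbert homologation with the Ohira–Bestmann reagent, methanolysis of the acetyl group frees the diazomethylphosphonate anion, which adds to the aldehyde, eliminates dimethyl phosphate in the Horner–Wadsworth–Emmons manner and, after loss of N2 and a 1,2-hydride shift of the alkylidene carbene, gives the terminal alkyne under conditions the three methoxy groups tolerate.

Step 5
Reactants: 8 1-ethynyl-2,3,4-trimethoxybenzene
Product: 10 3-(2,3,4-trimethoxyphenyl)propiolic acid, via lithium acetylide 9 (not isolated)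
Conditions: n-BuLi (1.1 equiv), THF, −78 °C; CO2 (dry gas), −78 to 0 °C; then 1 M HCl, 0 °C
Reagents that add atoms: carbon dioxide, O=C=O
Why: Deprotonation of the terminal alkyne and carboxylation of the lithium acetylide with CO2 is a standard route to arylpropiolic acids, and cold acidification should avoid decarboxylation.

Step 6
Reactants: 6 4,5-dimethoxy-2-(trimethylsilyl)phenyl trifluoromethanesulfonate; 10 3-(2,3,4-trimethoxyphenyl)propiolic acid
Product: 12 1-(2-hydroxy-4,5-dimethoxyphenyl)-3-(2,3,4-trimethoxyphenyl)prop-2-yn-1-one, via 4,5-dimethoxybenzyne 11 (not isolated)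
Conditions: 6 (1.5 equiv), CsF (4 equiv), THF, 125 °C, sealed tube; aq NH4Cl
Reagents that add atoms: none
Why: Fluoride attacks silicon of 6 and triflate leaves, releasing the symmetric aryne 11 slowly because CsF is sparingly soluble in THF; the cesium carboxylate of 10 adds through oxygen to one aryne carbon, and the ortho aryl anion so formed attacks the ester carbonyl beside it, passing through a four-membered alkoxide that opens to the ortho-acyl phenoxide, so that O1–C8a and C4–C4a are made in one operation. The closest known reaction type is the insertion of arynes into the carboxyl C–O bond of carboxylic acids to give 2-hydroxyaryl ketones, a net anionic acyl shift of the Fries type. No ring of the target is closed and no stereocentre is created here, ring C being left for step 7. Regiochemistry is not an issue because the two aryne carbons are equivalent, each meta to one methoxy group and para to the other. The selectivity that matters is acyl transfer against protonation of the aryl anion to the plain aryl ester, and it should be secured by the aprotic medium, by the excess of CsF that keeps the acid as its carboxylate, by the high temperature and by the carbonyl lying next to the carbanion. Attack at the carbonyl carbon is preferred to attack at the alkyne because the far alkyne carbon cannot be reached from the ortho position.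

Step 7
Reactants: 12 1-(2-hydroxy-4,5-dimethoxyphenyl)-3-(2,3,4-trimethoxyphenyl)prop-2-yn-1-one
Product: 13 6,7-dimethoxy-2-(2,3,4-trimethoxyphenyl)-4H-chromen-4-one
Conditions: K2CO3 (2 equiv), acetone, reflux
Reagents that add atoms: none
Why: Intramolecular oxa-Michael addition of the phenoxide to the ynone in the 6-endo-dig mode closes ring C, the aprotic medium favouring attack at the aryl-bearing alkyne carbon (future C2) because it gives a conjugated allenolate whereas 5-exo attack at the carbon next to the carbonyl would give an unstabilised vinyl anion that reverts, and protonation at C3 then gives the chromen-4-one.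

**Compound list**

1 | 3,4-dimethoxyphenol | COc1ccc(O)cc1OC | starting material
2 | 2-bromo-4,5-dimethoxyphenol | COc1cc(O)c(Br)cc1OC | intermediate
3 | (2-bromo-4,5-dimethoxyphenoxy)trimethylsilane | COc1cc(O[Si](C)(C)C)c(Br)cc1OC | intermediate
4 | [4,5-dimethoxy-2-(trimethylsilyloxy)phenyl]lithium | [Li]c1cc(OC)c(OC)cc1O[Si](C)(C)C | intermediate
5 | lithium 4,5-dimethoxy-2-(trimethylsilyl)phenoxide | [Li+].[O-]c1cc(OC)c(OC)cc1[Si](C)(C)C | intermediate
6 | 4,5-dimethoxy-2-(trimethylsilyl)phenyl trifluoromethanesulfonate | COc1cc(OS(=O)(=O)C(F)(F)F)c([Si](C)(C)C)cc1OC | intermediate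
7 | 2,3,4-trimethoxybenzaldehyde | COc1ccc(C=O)c(OC)c1OC | starting material
8 | 1-ethynyl-2,3,4-trimethoxybenzene | C#Cc1ccc(OC)c(OC)c1OC | intermediate
9 | lithium (2,3,4-trimethoxyphenyl)acetylide | [Li]C#Cc1ccc(OC)c(OC)c1OC | intermediate
10 | 3-(2,3,4-trimethoxyphenyl)propiolic acid | OC(=O)C#Cc1ccc(OC)c(OC)c1OC | intermediate
11 | 4,5-dimethoxybenzyne | COC1=CC#CC=C1OC | intermediate
12 | 1-(2-hydroxy-4,5-dimethoxyphenyl)-3-(2,3,4-trimethoxyphenyl)prop-2-yn-1-one | COc1cc(O)c(C(=O)C#Cc2ccc(OC)c(OC)c2OC)cc1OC | intermediate
13 | 6,7-dimethoxy-2-(2,3,4-trimethoxyphenyl)-4H-chromen-4-one | COc1cc2oc(-c3ccc(OC)c(OC)c3OC)cc(=O)c2cc1OC | target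

**Step count**

Total: 7 steps. Longest linear sequence: 5 steps (steps 1, 2, 3, 6, 7); the acid arm (steps 4, 5) converges at step 6.

**Steps most likely to fail, with fallbacks**

Step 6. The aryl anion may be protonated faster than it transfers the acyl group, ending at the O-aryl propiolate. The product phenoxide may also be arylated by a second aryne, or the propiolate may decarboxylate at 125 °C. The fallback sets out from 1 and 8 and comes back at 13. Iodination of 1 with N-iodosuccinimide (MeCN, 0 °C) at the same position as in step 1 should give 2-iodo-4,5-dimethoxyphenol F1. A carbonylative Sonogashira annulation of F1 with alkyne 8 (PdCl2(PPh3)2 cat., CO, Et2NH, 60–120 °C) then forms C4–C4a through an acylpalladium species. Ynone 12 arises in the flask, and the secondary amine medium closes it 6-endo to 13. O1–C8a is already in place in F1, so the aryne is no longer needed.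

Step 3. Halogen–metal exchange may be incomplete, or the aryllithium may be protonated before the silyl group migrates. Tf2O may also be consumed by ring-opening of THF, leaving desilylated or untriflated material. The fallback sets out from 2 and comes back at 6. It replaces the silyl migration by intermolecular C-silylation and moves the triflation out of THF.
- Phenol 2 is treated with n-BuLi (2.1 equiv, THF, −78 °C; the first equivalent deprotonates the hydroxyl, the second exchanges bromine) and then with excess Me3SiCl to give [4,5-dimethoxy-2-(trimethylsilyl)phenoxy]trimethylsilane F2.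
- Mild methanolysis of the O–Si bond (K2CO3, MeOH, rt) gives 4,5-dimethoxy-2-(trimethylsilyl)phenol F3, which can be purified.
- Triflation with Tf2O and pyridine in CH2Cl2 at 0 °C gives 6.

Step 7. The phenoxide may close 5-exo at the carbon next to the carbonyl and give the aurone, or the cyclisation may stall because the electron-rich, ortho-substituted aryl group deactivates the alkyne terminus. The fallback sets out from 12 and comes back at 13. Diethylamine (EtOH, rt) adds to the ynone in an aza-Michael reaction to give (E)-3-(diethylamino)-1-(2-hydroxy-4,5-dimethoxyphenyl)-3-(2,3,4-trimethoxyphenyl)prop-2-en-1-one F4. F4 is drawn as the E isomer; its geometry is lost on ring closure. On heating in EtOH the phenol attacks the amine-bearing carbon and diethylamine is expelled (addition–elimination), which can only give the six-membered ring.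

**Further compounds**

F1 | step 6 | 2-iodo-4,5-dimethoxyphenol | COc1cc(O)c(I)cc1OC
F2 | step 3 | [4,5-dimethoxy-2-(trimethylsilyl)phenoxy]trimethylsilane | COc1cc(O[Si](C)(C)C)c([Si](C)(C)C)cc1OC
F3 | step 3 | 4,5-dimethoxy-2-(trimethylsilyl)phenol | COc1cc(O)c([Si](C)(C)C)cc1OC
F4 | step 7 | (E)-3-(diethylamino)-1-(2-hydroxy-4,5-dimethoxyphenyl)-3-(2,3,4-trimethoxyphenyl)prop-2-en-1-one | CCN(CC)/C(=C/C(=O)c1cc(OC)c(OC)cc1O)c1ccc(OC)c(OC)c1OC
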